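**Strategy.** The route holds C5, C6 and C11, the contiguous stereocentres where the five-membered ring (C5–C6–C7–C8–C10) meets the seven-membered ring (C1–C2–C3–C4–C5–C6–C11), as a cyclopropane whose C5–C11 bond is temporary. One copper-carbene cyclopropanation of an acyclic diazo β-keto ester forms C5–C6, closes the cyclopentanone and fixes C6 and C11 relative to each other and in the absolute sense. Isopropyl cuprate then breaks C5–C11 with inversion at C11. The precursor is methyl (E)-2-diazo-3-oxo-8-silyloxyoct-6-enoate, made in four steps. A type II carbonyl-ene reaction later closes the seven-membered ring, and two tethered oxygen deliveries set C3 and the epoxide.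

Key step: step 5

Remarks on the chemistry:
- Atom numbers C1–C11 are those of the target used above. α is the face of the bicycle carrying H6; β is the face carrying H5. In the target, the C1 ester oxygen, the C3 hydroxyl, the C11 isopropyl group and the epoxide oxygen are α, and the C3 methyl is β.
- Assumption: (E)-but-2-ene-1,4-diol is taken as commercially available; it fixes the alkene geometry from the start.
- A tert-butyldiphenylsilyl ether is used on C1–O so that it survives the hot chloride of step 8.
- The (E)-alkene combined with inversion at C11 in step 6 gives the C6/C11 relationship of the target, and (1R,5S,6S)-8 is the enantiomer that maps onto it.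

Step 1
Reactants: 1 (E)-but-2-ene-1,4-diol
Product: 2 (E)-4-[(tert-butyldiphenylsilyl)oxy]but-2-en-1-ol
Conditions: NaH (1.0 equiv), THF, 0 °C to rt; then TBDPSCl (1.0 equiv)
Reagents that add atoms: tert-butyl(chloro)diphenylsilane, CC(C)(C)[Si](Cl)(c1ccccc1)c1ccccc1
Why: O-silylation of the sparingly soluble monosodium alkoxide of a symmetrical diol should stop cleanly at the mono-ether and leaves the (E)-alkene untouched.

Step 2
Reactants: 2 (E)-4-[(tert-butyldiphenylsilyl)oxy]but-2-en-1-ol
Product: 3 (E)-[(4-bromobut-2-en-1-yl)oxy](tert-butyl)diphenylsilane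
Conditions: CBr4, PPh3, CH2Cl2, 0 °C
Reagents that add atoms: carbon tetrabromide, BrC(Br)(Br)Br
Why: The Appel reaction converts a primary allylic alcohol into the unrearranged bromide under neutral conditions, with the alkene geometry and the silyl ether retained.

Step 3
Reactants: 4 methyl acetoacetate; 3 (E)-[(4-bromobut-2-en-1-yl)oxy](tert-butyl)diphenylsilane
Product: 6 methyl (E)-8-[(tert-butyldiphenylsilyl)oxy]-3-oxooct-6-enoate, via methyl acetoacetate dianion 5 (not isolated)
Conditions: NaH, THF, 0 °C; n-BuLi, 0 °C; then 3, 0 °C to rt; aq. NH4Cl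
Reagents that add atoms: none
Why: In this acetoacetate dianion γ-alkylation the more basic terminal carbanion attacks the primary allylic bromide by SN2, which should give the δ,ε-unsaturated β-keto ester with the (E)-geometry of 3 preserved.

Step 4
Reactants: 6 methyl (E)-8-[(tert-butyldiphenylsilyl)oxy]-3-oxooct-6-enoate
Product: 7 methyl (E)-8-[(tert-butyldiphenylsilyl)oxy]-2-diazo-3-oxooct-6-enoate
Conditions: p-ABSA, Et3N, MeCN, 0 °C to rt
Reagents that add atoms: 4-acetamidobenzenesulfonyl azide, CC(=O)Nc1ccc(cc1)S(=O)(=O)N=[N+]=[N-]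
Why: Regitz diazo transfer to the active methylene of a β-keto ester proceeds with mild amine base and tolerates the alkene and the silyl ether.

Step 5
Reactants: 7 methyl (E)-8-[(tert-butyldiphenylsilyl)oxy]-2-diazo-3-oxooct-6-enoate
Product: 8 methyl (1R,5S,6S)-6-{[(tert-butyldiphenylsilyl)oxy]methyl}-2-oxobicyclo[3.1.0]hexane-1-carboxylate
Conditions: CuOTf·½PhMe (5 mol%), t-Bu-bisoxazoline ligand (6 mol%; the antipode that delivers (1R,5S,6S)-8), toluene, 25–50 °C, slow addition of 7
Reagents that add atoms: none
Why: The Cu(I)–bisoxazoline complex decomposes 7 with loss of N2 to an electrophilic copper carbene at C5, which adds to the tethered C6=C11 alkene in a concerted, asynchronous [2+1] step that forms C5–C6 and C5–C11 together. The closest known reaction type is the catalytic asymmetric intramolecular cyclopropanation of δ,ε-unsaturated α-diazo β-keto esters and sulfones with chiral copper(I) bisoxazoline catalysts. The cyclopentanone closes in a 5-exo sense, C5 bonding to the proximal alkene carbon C6 across the three-atom tether C10–C8–C7, and the three-membered ring closes in the same event at the distal carbon C11, so the ring fusion can only be cis. The C6/C11 relationship follows from stereospecific syn addition to the (E)-alkene, which places C7 and the silyloxymethyl group trans on the cyclopropane (CH2OSi exo); C5 follows from the cis fusion, and the absolute sense of all three centres from the ligand enantiomer. The step needs enantioface selection and chemoselectivity for cyclopropanation over carbene dimerisation, C–H insertion and ylide formation; the first rests on the C2-symmetric ligand pocket reading the (E)-disubstituted alkene, the second on the absence of any sp3 C–H five atoms from the carbene carbon, on the bulky, weakly basic silyl ether oxygen and on slow addition.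

Step 6
Reactants: 8 methyl (1R,5S,6S)-6-{[(tert-butyldiphenylsilyl)oxy]methyl}-2-oxobicyclo[3.1.0]hexane-1-carboxylate; 9 isopropylmagnesium chloride
Product: 10 methyl (5S)-5-[(2S)-1-[(tert-butyldiphenylsilyl)oxy]-3-methylbutan-2-yl]-2-oxocyclopentane-1-carboxylate (C1 epimers and enol)
Conditions: i-PrMgCl (3 equiv), CuBr·SMe2 (1.5 equiv), THF, −40 to 0 °C; aq. NH4Cl
Reagents that add atoms: none
Why: In this homoconjugate addition of an organocuprate to a cyclopropane activated by both ketone and ester, SN2-type attack at the exocyclic cyclopropane carbon C11, whose bond to C5 overlaps best with the ketone π-system, should break C5–C11 with inversion at C11 and leave C6 untouched, which gives the target configuration at C11.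

Step 7
Reactants: 10 methyl (5S)-5-[(2S)-1-[(tert-butyldiphenylsilyl)oxy]-3-methylbutan-2-yl]-2-oxocyclopentane-1-carboxylate; 11 3-bromo-2-methylprop-1-ene (methallyl bromide)
Product: 12 methyl (5S)-5-[(2S)-1-[(tert-butyldiphenylsilyl)oxy]-3-methylbutan-2-yl]-1-(2-methylallyl)-2-oxocyclopentane-1-carboxylate (configuration at the new quaternary carbon not defined)
Conditions: K2CO3, acetone, reflux
Reagents that add atoms: none
Why: C-Alkylation of the cyclic β-keto ester enolate with a reactive allylic bromide is specific for C5, the only doubly activated position, and the configuration of the quaternary centre is irrelevant because step 8 erases it.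

Step 8
Reactants: 12 methyl (5S)-5-[(2S)-1-[(tert-butyldiphenylsilyl)oxy]-3-methylbutan-2-yl]-1-(2-methylallyl)-2-oxocyclopentane-1-carboxylate
Product: 13 (2S,3S)-3-[(2S)-1-[(tert-butyldiphenylsilyl)oxy]-3-methylbutan-2-yl]-2-(2-methylallyl)cyclopentan-1-one (2,3-trans)
Conditions: LiCl, H2O, DMSO, 150 °C
Reagents that add atoms: none
Why: Krapcho dealkoxycarbonylation (chloride SN2 at the ester methyl, then loss of CO2) leaves a C5–H ketone that equilibrates through its enol to the more stable 2,3-trans cyclopentanone, which sets C5 relative to C6.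

Step 9
Reactants: 13 (2S,3S)-3-[(2S)-1-[(tert-butyldiphenylsilyl)oxy]-3-methylbutan-2-yl]-2-(2-methylallyl)cyclopentan-1-one
Product: 14 (2S,3S)-3-[(2S)-1-hydroxy-3-methylbutan-2-yl]-2-(2-methylallyl)cyclopentan-1-one
Conditions: TBAF, THF, 0 °C to rt
Reagents that add atoms: none
Why: Fluoride cleaves the silyl ether to the primary alcohol, and the mildly basic medium can only reinforce the thermodynamic trans arrangement at C5.

Step 10
Reactants: 14 (2S,3S)-3-[(2S)-1-hydroxy-3-methylbutan-2-yl]-2-(2-methylallyl)cyclopentan-1-one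
Product: 15 (2S)-3-methyl-2-[(1S,2S)-2-(2-methylallyl)-3-oxocyclopentyl]butanal
Conditions: Dess–Martin periodinane, NaHCO3, CH2Cl2, 0 °C to rt; used at once
Reagents that add atoms: none
Why: Buffered Dess–Martin oxidation gives the aldehyde without over-oxidation and under conditions too mild to epimerise the α-stereocentre C11.

Step 11
Reactants: 15 (2S)-3-methyl-2-[(1S,2S)-2-(2-methylallyl)-3-oxocyclopentyl]butanal
Product: 16 5-hydroxy-7-methylidene-4-(propan-2-yl)octahydroazulen-1(2H)-one (trans-fused; C1–OH α; C11 i-Pr α; H5 β; H6 α)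
Conditions: Me2AlCl (2.5 equiv), CH2Cl2, −78 to −20 °C; aq. HCl
Reagents that add atoms: none
Why: In this Lewis-acid-promoted type II carbonyl-ene cyclisation the terminal alkene carbon (C2) bonds to the aldehyde carbon C1 while a methyl hydrogen passes to oxygen, which closes the seven-membered ring; the closed bicyclic transition state holds the aldehyde oxygen axial and the C11 isopropyl equatorial, so the C1 hydroxyl should form cis to the isopropyl group, and the ketone is a far poorer enophile.

Step 12
Reactants: 16 5-hydroxy-7-methylidene-4-(propan-2-yl)octahydroazulen-1(2H)-one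
Product: 17 tert-butyl carbonate of 16 at O–C1
Conditions: Boc2O, DMAP, MeCN, rt
Reagents that add atoms: di-tert-butyl dicarbonate, CC(C)(C)OC(=O)OC(=O)OC(C)(C)C
Why: DMAP-catalysed acylation of the secondary alcohol installs the carbonate that serves as the internal oxygen nucleophile of the next step.

Step 13
Reactants: 17 tert-butyl carbonate of 16 at O–C1
Product: 18 cyclic carbonate bridging O–C1 and O–C3 (both α) with CH2I on C3 (β) and the C10 ketone retained
Conditions: IBr, toluene/CH2Cl2, −80 °C; aq. Na2S2O3
Reagents that add atoms: iodine monobromide, IBr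
Why: In this iodocarbonate cyclisation the iodonium ion of the exocyclic alkene is opened at the tertiary carbon C3 by the carbonate carbonyl oxygen (6-exo, Markovnikov) with loss of the tert-butyl cation, and the six-membered bridge can only form cis, which sets C3 with its oxygen on the face of the C1 oxygen.

Step 14
Reactants: 18 cyclic iodocarbonate ketone
Product: 22 C8-methylidene C10 ketone (exocyclic enone of 18), via lithium enolate 19 (not isolated), via Mannich base 20 (not isolated), via trimethylammonium iodide 21 (not isolated)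
Conditions: LDA, THF, −78 °C; CH2=NMe2+ I−, −78 °C to rt; MeI, CH2Cl2; aq. NaHCO3
Reagents that add atoms: N,N-dimethylmethyleneiminium iodide (Eschenmoser's salt), C=[N+](C)C.[I-]
Why: Kinetic deprotonation takes the C8 methylene and not the ring-fusion methine C5, and the Mannich reaction of that enolate followed by quaternisation and β-elimination places the future C8 methyl carbon regiospecifically as an α-methylene group.

Step 15
Reactants: 22 C8-methylidene C10 ketone
Product: 23 C8-methylidene C10 alcohol (allylic alcohol; C10 configuration immaterial)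
Conditions: NaBH4, CeCl3·7H2O, MeOH, −40 °C
Reagents that add atoms: none
Why: Luche reduction gives 1,2-reduction of the enone and spares the carbonate and the neopentyl-type iodide; the new carbinol centre is destroyed in step 16.

Step 16
Reactants: 23 C8-methylidene C10 alcohol
Product: 26 iodomethyl cyclic carbonate with the C8-methyl C8=C10 cyclopentene, via sulfonylhydrazine adduct 24 (not isolated), via allylic diazene 25 (not isolated)
Conditions: 2-nitrobenzenesulfonylhydrazide, PPh3, DEAD, THF, −30 to 23 °C
Reagents that add atoms: none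
Why: Mitsunobu displacement by the sulfonylhydrazide, loss of arenesulfinic acid and retro-ene loss of N2 from the allylic diazene transfer hydrogen to the exocyclic CH2 and move the double bond into the ring, so the C8-methyl C8=C10 alkene forms without regiochemical ambiguity.

Step 17
Reactants: 26 iodomethyl cyclic carbonate with the C8=C10 alkene
Product: 28 2,7-dimethyl-4-(propan-2-yl)-3,3a,4,5,6,7,8,8a-octahydroazulene-5,7-diol (C1–OH α; C3–OH α; C3–CH3 β), via spiro-epoxy alcohol 27 (not isolated)
Conditions: LiAlH4, THF, 0 to 40 °C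
Reagents that add atoms: none
Why: Hydride cleaves the cyclic carbonate, the freed tertiary alkoxide closes onto CH2I to a spiro-epoxide, and hydride opens this at its CH2 terminus, so CH2I becomes CH3 with the C3–O bond of step 13 retained and the isolated alkene inert.

Step 18
Reactants: 29 3-hydroxy-4-methoxybenzoic acid (isovanillic acid)
Product: 31 3-[(tert-butyldimethylsilyl)oxy]-4-methoxybenzoic acid, via bis-silylated acid 30 (not isolated)
Conditions: TBSCl, imidazole, DMF, rt; then AcOH/THF/H2O, rt
Reagents that add atoms: tert-butyldimethylsilyl chloride, CC(C)(C)[Si](C)(C)Cl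
Why: Exhaustive silylation followed by selective hydrolysis of the labile silyl ester leaves the phenol masked as its aryl silyl ether.

Step 19
Reactants: 28 2,7-dimethyl-4-(propan-2-yl)-3,3a,4,5,6,7,8,8a-octahydroazulene-5,7-diol; 31 3-[(tert-butyldimethylsilyl)oxy]-4-methoxybenzoic acid
Product: 33 C1 3-[(tert-butyldimethylsilyl)oxy]-4-methoxybenzoate of 28, via mixed anhydride 32 (not isolated)
Conditions: 2,4,6-trichlorobenzoyl chloride, Et3N, THF, rt; then 28, DMAP, toluene, rt to 60 °C
Reagents that add atoms: none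
Why: Yamaguchi esterification acylates the secondary C1 hydroxyl selectively, because the tertiary C3 hydroxyl is too hindered, and leaves the latter free to direct step 20.

Step 20
Reactants: 33 C1 3-[(tert-butyldimethylsilyl)oxy]-4-methoxybenzoate of 28
Product: 34 silyl-protected target (C8–C10 α-epoxide)
Conditions: VO(acac)2 (cat.), t-BuOOH, CH2Cl2, 0 °C to rt
Reagents that add atoms: tert-butyl hydroperoxide, CC(C)(C)OO
Why: In this vanadium-catalysed hydroxyl-directed epoxidation the peroxo-vanadium ester of the α-oriented bishomoallylic C3 hydroxyl delivers oxygen to the α-face of the C8=C10 alkene, which sets C8 and C10 with the epoxide cis to H6, while ester and arene are inert.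

Step 21
Reactants: 34 silyl-protected target
Product: 35 CNP0106636.1
Conditions: TBAF, AcOH, THF, 0 °C
Reagents that add atoms: none
Why: Buffered fluoride cleaves the aryl silyl ether selectively and leaves the ester, the tertiary alcohol and the epoxide intact.

**Compound list**

1 | (E)-but-2-ene-1,4-diol | OC/C=C/CO | starting material
2 | (E)-4-[(tert-butyldiphenylsilyl)oxy]but-2-en-1-ol | OC/C=C/CO[Si](c1ccccc1)(c2ccccc2)C(C)(C)C | intermediate
3 | (E)-[(4-bromobut-2-en-1-yl)oxy](tert-butyl)diphenylsilane | BrC/C=C/CO[Si](c1ccccc1)(c2ccccc2)C(C)(C)C | intermediate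
4 | methyl acetoacetate | CC(=O)CC(=O)OC | starting material
5 | methyl acetoacetate dianion (sodium lithium dienolate; not isolated) | [Na+].[Li+].C=C([O-])C=C([O-])OC | intermediate
6 | methyl (E)-8-[(tert-butyldiphenylsilyl)oxy]-3-oxooct-6-enoate | COC(=O)CC(=O)CC/C=C/CO[Si](c1ccccc1)(c2ccccc2)C(C)(C)C | intermediate
7 | methyl (E)-8-[(tert-butyldiphenylsilyl)oxy]-2-diazo-3-oxooct-6-enoate | COC(=O)C(=[N+]=[N-])C(=O)CC/C=C/CO[Si](c1ccccc1)(c2ccccc2)C(C)(C)C | intermediate
8 | methyl (1R,5S,6S)-6-{[(tert-butyldiphenylsilyl)oxy]methyl}-2-oxobicyclo[3.1.0]hexane-1-carboxylate | COC(=O)[C@]12C(=O)CC[C@H]1[C@@H]2CO[Si](c3ccccc3)(c4ccccc4)C(C)(C)C | intermediate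
9 | isopropylmagnesium chloride | CC(C)[Mg]Cl | starting material
10 | methyl (5S)-5-[(2S)-1-[(tert-butyldiphenylsilyl)oxy]-3-methylbutan-2-yl]-2-oxocyclopentane-1-carboxylate (C1 epimers and enol) | CC(C)[C@H](CO[Si](c1ccccc1)(c2ccccc2)C(C)(C)C)[C@@H]3CCC(=O)C3C(=O)OC | intermediate
11 | 3-bromo-2-methylprop-1-ene | CC(=C)CBr | starting material
12 | methyl (5S)-5-[(2S)-1-[(tert-butyldiphenylsilyl)oxy]-3-methylbutan-2-yl]-1-(2-methylallyl)-2-oxocyclopentane-1-carboxylate (quaternary centre not defined) | CC(C)[C@H](CO[Si](c1ccccc1)(c2ccccc2)C(C)(C)C)[C@@H]3CCC(=O)C3(CC(C)=C)C(=O)OC | intermediate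
13 | (2S,3S)-3-[(2S)-1-[(tert-butyldiphenylsilyl)oxy]-3-methylbutan-2-yl]-2-(2-methylallyl)cyclopentan-1-one | CC(C)[C@H](CO[Si](c1ccccc1)(c2ccccc2)C(C)(C)C)[C@@H]3CCC(=O)[C@H]3CC(C)=C | intermediate
14 | (2S,3S)-3-[(2S)-1-hydroxy-3-methylbutan-2-yl]-2-(2-methylallyl)cyclopentan-1-one | CC(C)[C@H](CO)[C@@H]1CCC(=O)[C@H]1CC(C)=C | intermediate
15 | (2S)-3-methyl-2-[(1S,2S)-2-(2-methylallyl)-3-oxocyclopentyl]butanal | CC(C)[C@H](C=O)[C@@H]1CCC(=O)[C@H]1CC(C)=C | intermediate
16 | 5-hydroxy-7-methylidene-4-(propan-2-yl)octahydroazulen-1(2H)-one (trans-fused; C1–OH α, C11 i-Pr α) | O[C@@H]1CC(=C)C[C@H]2[C@@H](CCC2=O)[C@@H]1C(C)C | intermediate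
17 | tert-butyl carbonate of 16 at O–C1 | CC(C)(C)OC(=O)O[C@@H]1CC(=C)C[C@H]2[C@@H](CCC2=O)[C@@H]1C(C)C | intermediate
18 | cyclic carbonate bridging O–C1 and O–C3 (α), CH2I on C3 (β), C10 ketone | O=C1O[C@@H]2C[C@](CI)(O1)C[C@H]3[C@@H](CCC3=O)[C@@H]2C(C)C | intermediate
19 | lithium C8=C10 enolate of 18 (not isolated) | O=C1O[C@@H]2C[C@](CI)(O1)C[C@H]3[C@@H](CC=C3[O-])[C@@H]2C(C)C.[Li+] | intermediate
20 | C8-(dimethylaminomethyl) ketone (Mannich base; C8 epimers; not isolated) | O=C1O[C@@H]2C[C@](CI)(O1)C[C@H]3[C@@H](CC(CN(C)C)C3=O)[C@@H]2C(C)C | intermediate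
21 | C8-(trimethylammoniomethyl) ketone iodide (not isolated) | O=C1O[C@@H]2C[C@](CI)(O1)C[C@H]3[C@@H](CC(C[N+](C)(C)C)C3=O)[C@@H]2C(C)C.[I-] | intermediate
22 | C8-methylidene C10 ketone | O=C1O[C@@H]2C[C@](CI)(O1)C[C@H]3[C@@H](CC(=C)C3=O)[C@@H]2C(C)C | intermediate
23 | C8-methylidene C10 alcohol (C10 epimers) | O=C1O[C@@H]2C[C@](CI)(O1)C[C@H]3[C@@H](CC(=C)C3O)[C@@H]2C(C)C | intermediate
24 | N-(C10-yl)-N-(2-nitrobenzenesulfonyl)hydrazine (not isolated) | O=C1O[C@@H]2C[C@](CI)(O1)C[C@H]3[C@@H](CC(=C)C3N(N)S(=O)(=O)c4ccccc4[N+](=O)[O-])[C@@H]2C(C)C | intermediate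
25 | C10 allylic diazene (not isolated) | O=C1O[C@@H]2C[C@](CI)(O1)C[C@H]3[C@@H](CC(=C)C3N=N)[C@@H]2C(C)C | intermediate
26 | iodomethyl cyclic carbonate with C8-methyl C8=C10 alkene | O=C1O[C@@H]2C[C@](CI)(O1)C[C@H]3[C@@H](CC(C)=C3)[C@@H]2C(C)C | intermediate
27 | spiro-epoxy alcohol (C3–CH2–O epoxide, O α; C1–OH α; not isolated) | O[C@@H]1C[C@@]2(CO2)C[C@H]3[C@@H](CC(C)=C3)[C@@H]1C(C)C | intermediate
28 | 2,7-dimethyl-4-(propan-2-yl)-3,3a,4,5,6,7,8,8a-octahydroazulene-5,7-diol (C1–OH α, C3–OH α, C3–CH3 β) | O[C@@H]1C[C@](C)(O)C[C@H]2[C@@H](CC(C)=C2)[C@@H]1C(C)C | intermediate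
29 | 3-hydroxy-4-methoxybenzoic acid | COc1ccc(C(=O)O)cc1O | starting material
30 | tert-butyldimethylsilyl 3-[(tert-butyldimethylsilyl)oxy]-4-methoxybenzoate (not isolated) | COc1ccc(C(=O)O[Si](C)(C)C(C)(C)C)cc1O[Si](C)(C)C(C)(C)C | intermediate
31 | 3-[(tert-butyldimethylsilyl)oxy]-4-methoxybenzoic acid | COc1ccc(C(=O)O)cc1O[Si](C)(C)C(C)(C)C | intermediate
32 | 3-[(tert-butyldimethylsilyl)oxy]-4-methoxybenzoic 2,4,6-trichlorobenzoic anhydride (not isolated) | COc1ccc(C(=O)OC(=O)c2c(Cl)cc(Cl)cc2Cl)cc1O[Si](C)(C)C(C)(C)C | intermediate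
33 | C1 3-[(tert-butyldimethylsilyl)oxy]-4-methoxybenzoate of 28 | COc1ccc(C(=O)O[C@@H]2C[C@](C)(O)C[C@H]3[C@@H](CC(C)=C3)[C@@H]2C(C)C)cc1O[Si](C)(C)C(C)(C)C | intermediate
34 | silyl-protected target (C8–C10 α-epoxide) | COc1ccc(C(=O)O[C@@H]2C[C@](C)(O)C[C@H]3[C@@H](C[C@@]4(C)O[C@@H]34)[C@@H]2C(C)C)cc1O[Si](C)(C)C(C)(C)C | intermediate
35 | CNP0106636.1 | COc1ccc(C(=O)O[C@@H]2C[C@](C)(O)C[C@H]3[C@@H](C[C@@]4(C)O[C@@H]34)[C@@H]2C(C)C)cc1O | target

**Step count.** Total: 21 steps. Longest linear sequence: 20 steps (steps 1–17 and 19–21); step 18 prepares the acid partner.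

**Steps most likely to fail**

Step 5. Enantioface discrimination by the copper–bisoxazoline carbene may be incomplete for a methyl diazo keto ester, and carbene dimerisation may compete. The fallback changes the activating group to a sulfone, the substrate class for which this cyclopropanation is best established. It sets out from bromide 3. The dianion of 1-(phenylsulfonyl)propan-2-one (NaH, n-BuLi) is alkylated with 3 to give (E)-7-[(tert-butyldiphenylsilyl)oxy]-1-(phenylsulfonyl)hept-5-en-2-one F1. Diazo transfer gives the 1-diazo keto sulfone F2, and Cu(I)/bisoxazoline cyclopropanation gives 6-exo-(silyloxymethyl)-1-(phenylsulfonyl)bicyclo[3.1.0]hexan-2-one F3. Cuprate opening as in step 6 gives the 2-(phenylsulfonyl)cyclopentanone F4, and methallylation as in step 7 gives the 2-methallyl-2-(phenylsulfonyl)cyclopentanone F5. Reductive desulfonylation (SmI2, THF/MeOH) and equilibration of the enolisable centre return the route to ketone 13.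

Step 6. SN2 displacement by a secondary alkyl cuprate at a hindered cyclopropane carbon may be outrun by electron-transfer reduction of the ring or by 1,2-addition to the ketone. The fallback uses an sp2 nucleophile and sets out from 8. Isopropenylmagnesium bromide/CuBr·SMe2 should open the ring with the same inversion to give the isopropenyl keto ester F6. Hydrogenation of its 1,1-disubstituted alkene (H2, Pd/C, EtOAc) comes back to 10.

Step 11. Face selection at the aldehyde may be poor if a boat-like or stepwise Prins pathway competes with the closed chair-like ene transition state, so that C1 forms with the hydroxyl trans to the isopropyl group. The fallback sets C1 by SN2 inversion after the ring closure and sets out from 15. The cyclisation product of the other face, the C1-epimeric alcohol F7, is subjected to a Mitsunobu reaction with chloroacetic acid (PPh3, DIAD) to give the inverted chloroacetate F8. Cleavage with thiourea/NaHCO3 in EtOH comes back to 16.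

**Further compounds**

F1 | step 5 | (E)-7-[(tert-butyldiphenylsilyl)oxy]-1-(phenylsulfonyl)hept-5-en-2-one | O=C(CS(=O)(=O)c1ccccc1)CC/C=C/CO[Si](c2ccccc2)(c3ccccc3)C(C)(C)C
F2 | step 5 | (E)-7-[(tert-butyldiphenylsilyl)oxy]-1-diazo-1-(phenylsulfonyl)hept-5-en-2-one | O=C(C(=[N+]=[N-])S(=O)(=O)c1ccccc1)CC/C=C/CO[Si](c2ccccc2)(c3ccccc3)C(C)(C)C
F3 | step 5 | 6-exo-{[(tert-butyldiphenylsilyl)oxy]methyl}-1-(phenylsulfonyl)bicyclo[3.1.0]hexan-2-one (absolute sense as in 8) | O=S(=O)(c1ccccc1)[C@]23C(=O)CC[C@H]2[C@@H]3CO[Si](c4ccccc4)(c5ccccc5)C(C)(C)C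
F4 | step 5 | 3-[(2S)-1-[(tert-butyldiphenylsilyl)oxy]-3-methylbutan-2-yl]-2-(phenylsulfonyl)cyclopentan-1-one (C2 epimers) | CC(C)[C@H](CO[Si](c1ccccc1)(c2ccccc2)C(C)(C)C)[C@@H]3CCC(=O)C3S(=O)(=O)c4ccccc4
F5 | step 5 | 3-[(2S)-1-[(tert-butyldiphenylsilyl)oxy]-3-methylbutan-2-yl]-2-(2-methylallyl)-2-(phenylsulfonyl)cyclopentan-1-one | CC(C)[C@H](CO[Si](c1ccccc1)(c2ccccc2)C(C)(C)C)[C@@H]3CCC(=O)C3(CC(C)=C)S(=O)(=O)c4ccccc4
F6 | step 6 | methyl 5-[1-[(tert-butyldiphenylsilyl)oxy]-3-methylbut-3-en-2-yl]-2-oxocyclopentane-1-carboxylate (C6 and C11 as in 10) | C=C(C)[C@H](CO[Si](c1ccccc1)(c2ccccc2)C(C)(C)C)[C@@H]3CCC(=O)C3C(=O)OC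
F7 | step 11 | C1 epimer of 16 (C1–OH β) | O[C@H]1CC(=C)C[C@H]2[C@@H](CCC2=O)[C@@H]1C(C)C
F8 | step 11 | chloroacetate of 16 (C1–O α) | ClCC(=O)O[C@@H]1CC(=C)C[C@H]2[C@@H](CCC2=O)[C@@H]1C(C)C
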